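**Plan**
- Retrosynthesis cuts, in this order: the C8–O acyl bond (side-chain diester acid), the C1/C10 oxirane, the lactone (C11=C13, then O6–C12 and C7–C11), and last the ring bond C8–C9 with C1–C6 re-joined, which folds the ten-membered ring back to a cyclohexenol.
- Feature used (germacrane numbering): C1–C2–C3(O)–C4(Me)=C5–C6(O), with C10(Me)=C9 attached to C1, is an oxygenated p-menthadiene. Its C1–C6 bond lies across the ten-membered ring from C8–C9, so a six-membered ring C1–C6 with a vinyl group on C6 and the isopropenyl group on C1 contains the 1,5-diene C8=C7–C6–C1–C10=C9.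
- Forward: (S)-carvone gives the six-membered enone; an E-alkoxyvinyl group is added at C6; the anionic oxy-Cope shift makes the ten-membered ring; C7 alkylation and C6 reduction close the γ-lactone ring; then methylenation, O8 acylation with the separately built diester acid, the oxirane ring and desilylation.
- Stereochemistry: C3 comes from the carvone epoxide and survives the Wharton shift; the carvone stereocentre (C1) directs the vinyl addition at C6, and the C1/C6 pair is passed on to C8 through the chair; C7, C6 and C1/C10 are then set by attack on the exposed face of the ten-membered ring.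

Key step: step 8

Assumption: germacrane numbering is used in all explanations from the start (carvone C1–C6 become C5, C4, C3, C2, C1, C6; its isopropenyl group supplies C10, C9 and C14), and the ten-membered ring conformers are taken to equilibrate at the temperatures of steps 9, 10 and 23.

**Step 1**
Reactants: 1 (S)-carvone
Product: 2 (1S,4S,6S)-1-methyl-4-(prop-1-en-2-yl)-7-oxabicyclo[4.1.0]heptan-2-one
Conditions: 30% H2O2, NaOH (cat.), MeOH, 0 °C
Reagents that add atoms: hydrogen peroxide, OO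
Why: Weitz–Scheffer epoxidation: hydroperoxide adds to the enone β-carbon C3 anti to the C1 isopropenyl group and the enolate closes the oxirane, so the future C3–O bond is set trans to the isopropenyl group while the isolated isopropenyl olefin is inert to the nucleophilic oxidant.

**Step 2**
Reactants: 2 (1S,4S,6S)-1-methyl-4-(prop-1-en-2-yl)-7-oxabicyclo[4.1.0]heptan-2-one
Product: 4 (1S,5R)-2-methyl-5-(prop-1-en-2-yl)cyclohex-2-en-1-ol (trans-carveol), via epoxy hydrazone 3 (not isolated)
Conditions: N2H4·H2O, AcOH (cat.), MeOH, 0 → 25 °C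
Reagents that add atoms: none
Why: Wharton transposition: the epoxy hydrazone collapses with loss of N2 to the allylic alcohol, which moves the olefin to C4=C5 and leaves the C3–O bond and its configuration untouched, so the hydroxyl stays trans to the isopropenyl group.

**Step 3**
Reactants: 4 (1S,5R)-2-methyl-5-(prop-1-en-2-yl)cyclohex-2-en-1-ol
Product: 5 tert-butyldimethyl{[(1S,5R)-2-methyl-5-(prop-1-en-2-yl)cyclohex-2-en-1-yl]oxy}silane
Conditions: TBSCl, imidazole, DMF, 25 °C
Reagents that add atoms: tert-butyldimethylsilyl chloride, CC(C)(C)[Si](C)(C)Cl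
Why: Routine imidazole-promoted silylation of a secondary allylic alcohol, with no change at C3 or C1.

**Step 4**
Reactants: 5 tert-butyldimethyl{[(1S,5R)-2-methyl-5-(prop-1-en-2-yl)cyclohex-2-en-1-yl]oxy}silane
Product: 6 (4S,6R)-4-[(tert-butyldimethylsilyl)oxy]-3-methyl-6-(prop-1-en-2-yl)cyclohex-2-en-1-one
Conditions: CrO3, 3,5-dimethylpyrazole, CH2Cl2, −20 °C
Reagents that add atoms: chromium trioxide, O=[Cr](=O)=O
Why: Allylic C–H oxidation with the CrO3–3,5-dimethylpyrazole complex: the C6 methylene is the only ring allylic position that can be taken to a ketone without touching the hindered C3–H geminal to the silyl ether, so the C6 enone conjugated with C4=C5 should form with C1 and C3 unchanged.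

**Step 5**
Reactants: 7 4-methoxybenzyl alcohol; 8 trichloroethylene
Product: 11 1-(ethynyloxymethyl)-4-methoxybenzene, via dichlorovinyl ether 9 (not isolated), via lithium alkynyl ether 10 (not isolated)
Conditions: KH, THF, 0 → 25 °C; then n-BuLi (2.5 equiv), −78 → −40 °C; then MeOH, −78 °C
Reagents that add atoms: none
Why: Known one-pot ynol ether synthesis: base-mediated addition of the alcohol to trichloroethylene with loss of chloride gives the dichlorovinyl ether, and two equivalents of n-BuLi then bring about dehydrochlorination and chlorine–lithium exchange to the lithium alkynyl ether, which is protonated cold.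

**Step 6**
Reactants: 11 1-(ethynyloxymethyl)-4-methoxybenzene
Product: 13 (E)-1-iodo-2-[(4-methoxyphenyl)methoxy]ethene, via vinylzirconocene chloride 12 (not isolated)
Conditions: Cp2Zr(H)Cl, THF, 25 °C; then I2, 0 °C
Reagents that add atoms: iodine, [I][I]
Why: Hydrozirconation is a syn addition that places zirconium on the terminal carbon, and iodinolysis of the carbon–zirconium bond with retention gives the E iodide.

**Step 7**
Reactants: 13 (E)-1-iodo-2-[(4-methoxyphenyl)methoxy]ethene; 6 (4S,6R)-4-[(tert-butyldimethylsilyl)oxy]-3-methyl-6-(prop-1-en-2-yl)cyclohex-2-en-1-one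
Product: 15 (1R,4S,6R)-4-[(tert-butyldimethylsilyl)oxy]-1-{(E)-2-[(4-methoxyphenyl)methoxy]ethenyl}-3-methyl-6-(prop-1-en-2-yl)cyclohex-2-en-1-ol, via vinyllithium 14 (not isolated)
Conditions: t-BuLi (2 equiv), Et2O, −78 °C; then 6, THF, −78 °C; then H2O
Reagents that add atoms: none
Why: Iodine–lithium exchange with retention gives the E vinyllithium (held at −78 °C so that it does not eliminate to acetylene), which adds 1,2 to the enone carbonyl from the face opposite the adjacent pseudo-equatorial C1 isopropenyl group (equatorial attack, as in additions of alkenyllithiums to isopiperitenone), setting the C6 carbinol with the two alkenyl groups trans.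

**Step 8**
Reactants: 15 (1R,4S,6R)-4-[(tert-butyldimethylsilyl)oxy]-1-{(E)-2-[(4-methoxyphenyl)methoxy]ethenyl}-3-methyl-6-(prop-1-en-2-yl)cyclohex-2-en-1-ol
Product: 18 tert-butyl{[(1S,2Z,4Z,6R,8E)-6-[(4-methoxyphenyl)methoxy]-2,8-dimethyl-4-[(trimethylsilyl)oxy]cyclodeca-2,4,8-trien-1-yl]oxy}dimethylsilane, via potassium alkoxide 16 (not isolated), via potassium enolate 17 (not isolated)
Conditions: KH, 18-crown-6, THF, 0 → 25 °C; then Me3SiCl, Et3N, −78 °C
Reagents that add atoms: chlorotrimethylsilane, C[Si](C)(C)Cl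
Why: KH with 18-crown-6 gives the dissociated potassium alkoxide 16, whose oxyanion weakens the adjacent C1–C6 bond, and the 1,5-diene C8=C7–C6–C1–C10=C9 undergoes an anionic oxy-Cope [3,3] shift through a chair in which the ring bonds C6–C5 and C1–C2 and the C8 alkoxy group are equatorial. The closest known reaction is the anionic oxy-Cope ring expansion of trans-1,2-dialkenylcyclohexanols to cyclodec-5-enones, including adducts of isopiperitenone. No ring is closed by an end-to-end attack: the ten-membered ring appears by four-atom ring expansion when C8–C9 forms across the six-membered ring while the shared C1–C6 bond breaks. The single new stereocentre, C8, is fixed as R by the chair together with the E enol ether (oxygen equatorial) and the 1R,6R configuration (germacrane numbering) of 15; the same chair gives the E C1=C10 olefin, and C4=C5 stays Z because it was the cyclohexene double bond. The step needs chair over boat selectivity, which the trans (diequatorial) placing of the two alkenyl groups secures, and the C1 and C6 stereocentres are spent in the process. Silylation of potassium enolate 17 at −78 °C traps the regiodefined C6=C7 enolate before it can expel the C8 alkoxy group.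

**Step 9**
Reactants: 18 tert-butyl{[(1S,2Z,4Z,6R,8E)-6-[(4-methoxyphenyl)methoxy]-2,8-dimethyl-4-[(trimethylsilyl)oxy]cyclodeca-2,4,8-trien-1-yl]oxy}dimethylsilane; 19 methyl bromoacetate
Product: 21 methyl (3S,7R,8R)-3-[(tert-butyldimethylsilyl)oxy]-8-[(4-methoxyphenyl)methoxy]-6-oxo-13-norgermacra-1(10)E,4Z-dien-12-oate, via lithium enolate 20 (not isolated)
Conditions: MeLi, THF, 0 °C; then 19, −78 → −30 °C
Reagents that add atoms: none
Why: MeLi cleaves the O–SiMe3 bond to give the lithium enolate without equilibration, the lithium is held between O6 and the C8 ether oxygen in a six-membered chelate, and SN2 alkylation by the bromoacetate then occurs at C7 on the exposed face anti to C9, which places C11 cis to the C8 oxygen (7R).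

**Step 10**
Reactants: 21 methyl (3S,7R,8R)-3-[(tert-butyldimethylsilyl)oxy]-8-[(4-methoxyphenyl)methoxy]-6-oxo-13-norgermacra-1(10)E,4Z-dien-12-oate
Product: 23 (3S,6R,7R,8R)-3-[(tert-butyldimethylsilyl)oxy]-8-[(4-methoxyphenyl)methoxy]-13-norgermacra-1(10)E,4Z-dien-12,6-olide, via hydroxy ester 22 (not isolated)
Conditions: NaBH4, CeCl3·7H2O, MeOH, −40 → 0 °C; then PPTS (cat.), CH2Cl2, 25 °C
Reagents that add atoms: none
Why: Luche reduction attacks only the enone carbonyl (1,2), hydride approaching C6 from the outer face so that O6 ends up trans to C11 (6R), and the resulting γ-hydroxy ester closes to the γ-lactone by 5-exo-trig acyl substitution with loss of methanol.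

**Step 11**
Reactants: 23 (3S,6R,7R,8R)-3-[(tert-butyldimethylsilyl)oxy]-8-[(4-methoxyphenyl)methoxy]-13-norgermacra-1(10)E,4Z-dien-12,6-olide
Product: 25 (3S,6R,7R,8R)-3-[(tert-butyldimethylsilyl)oxy]-13-(dimethylamino)-8-[(4-methoxyphenyl)methoxy]germacra-1(10)E,4Z-dien-12,6-olide (C11 epimers), via lactone lithium enolate 24 (not isolated)
Conditions: LiN(iPr)2, THF, −78 °C; then Me2N=CH2+ I−, −78 → 0 °C
Reagents that add atoms: dimethylmethyleneammonium iodide, C=[N+](C)C.[I-]
Why: Mannich reaction of the lactone enolate (C11 is the only acidic position) with the preformed iminium salt; the new C11 centre is of no consequence because it becomes sp2 in step 12.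

**Step 12**
Reactants: 25 (3S,6R,7R,8R)-3-[(tert-butyldimethylsilyl)oxy]-13-(dimethylamino)-8-[(4-methoxyphenyl)methoxy]germacra-1(10)E,4Z-dien-12,6-olide
Product: 27 (3S,6R,7R,8R)-3-[(tert-butyldimethylsilyl)oxy]-8-[(4-methoxyphenyl)methoxy]germacra-1(10)E,4Z,11(13)-trien-12,6-olide, via trimethylammonium iodide 26 (not isolated)
Conditions: MeI, MeOH, 25 °C; then NaHCO3 (aq.), EtOAc, 25 °C
Reagents that add atoms: none
Why: Quaternisation of the amine followed by base-induced β-elimination of trimethylamine (Hofmann-type, E1cB through the lactone enolate) gives the exocyclic C11=C13 olefin.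

**Step 13**
Reactants: 27 (3S,6R,7R,8R)-3-[(tert-butyldimethylsilyl)oxy]-8-[(4-methoxyphenyl)methoxy]germacra-1(10)E,4Z,11(13)-trien-12,6-olide
Product: 28 (3S,6R,7R,8R)-3-[(tert-butyldimethylsilyl)oxy]-8-hydroxygermacra-1(10)E,4Z,11(13)-trien-12,6-olide
Conditions: DDQ, CH2Cl2/pH 7 buffer, 0 °C
Reagents that add atoms: none
Why: Oxidative cleavage of the p-methoxybenzyl ether by DDQ (benzylic hydride abstraction, hydrolysis of the oxocarbenium ion) is selective for the electron-rich arene and does not break the C8–O bond, so C8 keeps its configuration.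

**Step 14**
Reactants: 29 acetaldehyde; 30 tert-butyl acrylate
Product: 31 tert-butyl 3-hydroxy-2-methylidenebutanoate (racemic)
Conditions: DABCO (cat.), dioxane/H2O, 25 °C
Reagents that add atoms: none
Why: Baylis–Hillman reaction: DABCO adds to the acrylate and the resulting ammonium enolate attacks acetaldehyde; the carbinol centre is racemic and is erased in step 15.

**Step 15**
Reactants: 31 tert-butyl 3-hydroxy-2-methylidenebutanoate
Product: 32 tert-butyl (2Z)-2-(bromomethyl)but-2-enoate
Conditions: NBS, Me2S, CH2Cl2, 0 → 25 °C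
Reagents that add atoms: N-bromosuccinimide, O=C1CCC(=O)N1Br
Why: The alcohol is activated as an alkoxysulfonium salt by the NBS–Me2S reagent and displaced by bromide in SN2' fashion, which gives the conjugated trisubstituted olefin with the methyl group trans to the ester (Z bromide), the usual outcome for Baylis–Hillman alcohols of esters.

**Step 16**
Reactants: 33 (tert-butyldimethylsilyloxy)acetaldehyde; 30 tert-butyl acrylate
Product: 34 tert-butyl 4-[(tert-butyldimethylsilyl)oxy]-3-hydroxy-2-methylidenebutanoate (racemic)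
Conditions: DABCO (cat.), dioxane/H2O, 25 °C
Reagents that add atoms: none
Why: Baylis–Hillman reaction of the acrylate with the reactive α-silyloxy aldehyde under DABCO catalysis; the racemic carbinol centre is erased in step 17.

**Step 17**
Reactants: 34 tert-butyl 4-[(tert-butyldimethylsilyl)oxy]-3-hydroxy-2-methylidenebutanoate
Product: 35 tert-butyl (2Z)-2-(bromomethyl)-4-[(tert-butyldimethylsilyl)oxy]but-2-enoate
Conditions: NBS, Me2S, CH2Cl2, 0 → 25 °C
Reagents that add atoms: N-bromosuccinimide, O=C1CCC(=O)N1Br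
Why: Same SN2' bromination through the alkoxysulfonium salt; the silyloxymethyl group ends up trans to the ester (Z bromide) and the neutral conditions spare the silyl ether and the tert-butyl ester.

**Step 18**
Reactants: 35 tert-butyl (2Z)-2-(bromomethyl)-4-[(tert-butyldimethylsilyl)oxy]but-2-enoate
Product: 36 tert-butyl (2E)-2-(acetoxymethyl)-4-[(tert-butyldimethylsilyl)oxy]but-2-enoate
Conditions: CsOAc, DMF, 25 °C
Reagents that add atoms: cesium acetate, CC(=O)[O-].[Cs+]
Why: SN2 displacement of the primary allylic bromide by acetate in DMF, which leaves the olefin geometry untouched (the descriptor becomes E only through the priority change).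

**Step 19**
Reactants: 36 tert-butyl (2E)-2-(acetoxymethyl)-4-[(tert-butyldimethylsilyl)oxy]but-2-enoate
Product: 38 (2E)-2-(acetoxymethyl)-4-[(tert-butyldimethylsilyl)oxy]but-2-enoic acid, via trimethylsilyl ester 37 (not isolated)
Conditions: Me3SiOTf, 2,6-lutidine, CH2Cl2, 0 °C; then H2O
Reagents that add atoms: none
Why: Silyl triflate converts the tert-butyl ester into the trimethylsilyl ester with loss of isobutene while 2,6-lutidine buffers the acid, conditions that spare the silyl ether and the allylic acetate; water then frees the carboxylic acid.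

**Step 20**
Reactants: 38 (2E)-2-(acetoxymethyl)-4-[(tert-butyldimethylsilyl)oxy]but-2-enoic acid; 32 tert-butyl (2Z)-2-(bromomethyl)but-2-enoate
Product: 40 tert-butyl (2E)-2-[({(2E)-2-(acetoxymethyl)-4-[(tert-butyldimethylsilyl)oxy]but-2-enoyl}oxy)methyl]but-2-enoate, via cesium carboxylate 39 (not isolated)
Conditions: Cs2CO3, DMF, 0 °C; then 32, 25 °C
Reagents that add atoms: none
Why: O-Alkylation of the cesium carboxylate by the primary allylic bromide (SN2; carboxylates without amine catalysis attack the CH2Br carbon), which joins the two butenoate units with both olefin geometries retained.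

**Step 21**
Reactants: 40 tert-butyl (2E)-2-[({(2E)-2-(acetoxymethyl)-4-[(tert-butyldimethylsilyl)oxy]but-2-enoyl}oxy)methyl]but-2-enoate
Product: 42 (2E)-2-[({(2E)-2-(acetoxymethyl)-4-[(tert-butyldimethylsilyl)oxy]but-2-enoyl}oxy)methyl]but-2-enoic acid, via trimethylsilyl ester 41 (not isolated)
Conditions: Me3SiOTf, 2,6-lutidine, CH2Cl2, 0 °C; then H2O
Reagents that add atoms: none
Why: Same silyl triflate cleavage of the tert-butyl ester by way of the trimethylsilyl ester, leaving the two allylic esters and the silyl ether intact.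

**Step 22**
Reactants: 42 (2E)-2-[({(2E)-2-(acetoxymethyl)-4-[(tert-butyldimethylsilyl)oxy]but-2-enoyl}oxy)methyl]but-2-enoic acid; 28 (3S,6R,7R,8R)-3-[(tert-butyldimethylsilyl)oxy]-8-hydroxygermacra-1(10)E,4Z,11(13)-trien-12,6-olide
Product: 44 (3S,6R,7R,8R)-3-[(tert-butyldimethylsilyl)oxy]-8-{(2E)-2-[({(2E)-2-(acetoxymethyl)-4-[(tert-butyldimethylsilyl)oxy]but-2-enoyl}oxy)methyl]but-2-enoyloxy}germacra-1(10)E,4Z,11(13)-trien-12,6-olide, via mixed anhydride 43 (not isolated)
Conditions: 2,4,6-Cl3C6H2COCl, Et3N, THF, 25 °C; then 28, DMAP, toluene, 25 °C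
Reagents that add atoms: none
Why: Yamaguchi esterification: the mixed anhydride transfers the α,β-unsaturated acyl group by way of the acylpyridinium ion to the secondary C8 hydroxyl; the C8–O bond is not broken and the stable E (tiglate-type) olefin geometry of the acyl group is kept.

**Step 23**
Reactants: 44 (3S,6R,7R,8R)-3-[(tert-butyldimethylsilyl)oxy]-8-{(2E)-2-[({(2E)-2-(acetoxymethyl)-4-[(tert-butyldimethylsilyl)oxy]but-2-enoyl}oxy)methyl]but-2-enoyloxy}germacra-1(10)E,4Z,11(13)-trien-12,6-olide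
Product: 45 (1R,3S,6R,7R,8R,10R)-3-[(tert-butyldimethylsilyl)oxy]-1,10-epoxy-8-{(2E)-2-[({(2E)-2-(acetoxymethyl)-4-[(tert-butyldimethylsilyl)oxy]but-2-enoyl}oxy)methyl]but-2-enoyloxy}germacra-4Z,11(13)-dien-12,6-olide
Conditions: mCPBA (1.1 equiv), NaHCO3, CH2Cl2, 0 °C
Reagents that add atoms: 3-chloroperbenzoic acid, O=C(OO)c1cccc(Cl)c1
Why: Prilezhaev epoxidation: C1=C10 is the only electron-rich double bond without allylic oxygen (C4=C5 is deactivated by the C3 and C6 C–O bonds, the other three are acrylate-type), the concerted syn addition keeps C2 and C9 trans, and attack on the outer face of the E olefin in the lactone-fused ring, with the C14 methyl on the side of C11, should give the 1R,10R oxirane.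

**Step 24**
Reactants: 45 (1R,3S,6R,7R,8R,10R)-3-[(tert-butyldimethylsilyl)oxy]-1,10-epoxy-8-{(2E)-2-[({(2E)-2-(acetoxymethyl)-4-[(tert-butyldimethylsilyl)oxy]but-2-enoyl}oxy)methyl]but-2-enoyloxy}germacra-4Z,11(13)-dien-12,6-olide
Product: 46 (1R,3S,6R,7R,8R,10R)-1,10-epoxy-3-hydroxy-8-{(2E)-2-[({(2E)-2-(acetoxymethyl)-4-hydroxybut-2-enoyl}oxy)methyl]but-2-enoyloxy}germacra-4Z,11(13)-dien-12,6-olide (CNP0193678.1)
Conditions: HF·pyridine, pyridine, THF, 0 → 25 °C
Reagents that add atoms: none
Why: Fluoride cleaves both Si–O bonds (secondary C3 and primary side-chain silyl ethers) under pyridine-buffered conditions that are mild enough for the oxirane, the allylic esters and the α-methylene lactone; no stereocentre is touched.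

**Compound list**
1 | (S)-carvone, (5S)-2-methyl-5-(prop-1-en-2-yl)cyclohex-2-en-1-one | CC1=CC[C@@H](CC1=O)C(C)=C | starting material
2 | (1S,4S,6S)-1-methyl-4-(prop-1-en-2-yl)-7-oxabicyclo[4.1.0]heptan-2-one | C1C(=O)[C@@]2(C)O[C@H]2C[C@@H]1C(C)=C | intermediate
3 | epoxy hydrazone of 2 (formed in the flask) | C1C(=NN)[C@@]2(C)O[C@H]2C[C@@H]1C(C)=C | intermediate
4 | (1S,5R)-2-methyl-5-(prop-1-en-2-yl)cyclohex-2-en-1-ol (trans-carveol) | C1C=C(C)[C@@H](O)C[C@@H]1C(C)=C | intermediate
5 | tert-butyldimethyl{[(1S,5R)-2-methyl-5-(prop-1-en-2-yl)cyclohex-2-en-1-yl]oxy}silane | C1C=C(C)[C@@H](O[Si](C)(C)C(C)(C)C)C[C@@H]1C(C)=C | intermediate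
6 | (4S,6R)-4-[(tert-butyldimethylsilyl)oxy]-3-methyl-6-(prop-1-en-2-yl)cyclohex-2-en-1-one | O=C1C=C(C)[C@@H](O[Si](C)(C)C(C)(C)C)C[C@@H]1C(C)=C | intermediate
7 | 4-methoxybenzyl alcohol | COc1ccc(CO)cc1 | starting material
8 | trichloroethylene | ClC=C(Cl)Cl | starting material
9 | 1-{[(E)-1,2-dichloroethenyl]oxymethyl}-4-methoxybenzene (dichlorovinyl ether, formed in the flask) | Cl/C=C(/Cl)OCc1ccc(OC)cc1 | intermediate
10 | lithium 2-[(4-methoxyphenyl)methoxy]ethynide (lithium alkynyl ether, formed in the flask) | [Li]C#COCc1ccc(OC)cc1 | intermediate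
11 | 1-(ethynyloxymethyl)-4-methoxybenzene | C#COCc1ccc(OC)cc1 | intermediate
12 | chlorobis(cyclopentadienyl){(E)-2-[(4-methoxyphenyl)methoxy]ethenyl}zirconium (formed in the flask) | Cl[Zr](/C=C/OCc1ccc(OC)cc1)(C1C=CC=C1)C1C=CC=C1 | intermediate
13 | (E)-1-iodo-2-[(4-methoxyphenyl)methoxy]ethene | I/C=C/OCc1ccc(OC)cc1 | intermediate
14 | (E)-2-[(4-methoxyphenyl)methoxy]ethenyllithium (formed in the flask) | [Li]/C=C/OCc1ccc(OC)cc1 | intermediate
15 | (1R,4S,6R)-4-[(tert-butyldimethylsilyl)oxy]-1-{(E)-2-[(4-methoxyphenyl)methoxy]ethenyl}-3-methyl-6-(prop-1-en-2-yl)cyclohex-2-en-1-ol | O[C@]1(/C=C/OCc2ccc(OC)cc2)C=C(C)[C@@H](O[Si](C)(C)C(C)(C)C)C[C@@H]1C(C)=C | intermediate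
16 | potassium alkoxide of 15 (formed in the flask) | [K+].[O-][C@]1(/C=C/OCc2ccc(OC)cc2)C=C(C)[C@@H](O[Si](C)(C)C(C)(C)C)C[C@@H]1C(C)=C | intermediate
17 | potassium C6 enolate of the ten-membered trienone (C5 and C8 trans on C6=C7; formed in the flask) | [K+].C1/C(C)=C/C[C@H](O[Si](C)(C)C(C)(C)C)/C(C)=C\C([O-])=C\[C@@H]1OCc2ccc(OC)cc2 | intermediate
18 | tert-butyl{[(1S,2Z,4Z,6R,8E)-6-[(4-methoxyphenyl)methoxy]-2,8-dimethyl-4-[(trimethylsilyl)oxy]cyclodeca-2,4,8-trien-1-yl]oxy}dimethylsilane | C1/C(C)=C/C[C@H](O[Si](C)(C)C(C)(C)C)/C(C)=C\C(O[Si](C)(C)C)=C\[C@@H]1OCc2ccc(OC)cc2 | intermediate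
19 | methyl bromoacetate | COC(=O)CBr | starting material
20 | lithium C6 enolate corresponding to 18 (formed in the flask) | [Li+].C1/C(C)=C/C[C@H](O[Si](C)(C)C(C)(C)C)/C(C)=C\C([O-])=C\[C@@H]1OCc2ccc(OC)cc2 | intermediate
21 | methyl (3S,7R,8R)-3-[(tert-butyldimethylsilyl)oxy]-8-[(4-methoxyphenyl)methoxy]-6-oxo-13-norgermacra-1(10)E,4Z-dien-12-oate | COC(=O)C[C@H]1C(=O)/C=C(/C)[C@@H](O[Si](C)(C)C(C)(C)C)C/C=C(C)/C[C@H]1OCc1ccc(OC)cc1 | intermediate
22 | methyl (3S,6R,7S,8R)-3-[(tert-butyldimethylsilyl)oxy]-6-hydroxy-8-[(4-methoxyphenyl)methoxy]-13-norgermacra-1(10)E,4Z-dien-12-oate (C7 geometry as in 21, descriptor changed by priorities; formed in the flask) | COC(=O)C[C@H]1[C@H](O)/C=C(/C)[C@@H](O[Si](C)(C)C(C)(C)C)C/C=C(C)/C[C@H]1OCc1ccc(OC)cc1 | intermediate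
23 | (3S,6R,7R,8R)-3-[(tert-butyldimethylsilyl)oxy]-8-[(4-methoxyphenyl)methoxy]-13-norgermacra-1(10)E,4Z-dien-12,6-olide | C1C(=O)O[C@@H]2/C=C(/C)[C@@H](O[Si](C)(C)C(C)(C)C)C/C=C(C)/C[C@@H](OCc3ccc(OC)cc3)[C@@H]12 | intermediate
24 | lithium enolate of lactone 23 (formed in the flask) | [Li+].C1=C([O-])O[C@@H]2/C=C(/C)[C@@H](O[Si](C)(C)C(C)(C)C)C/C=C(C)/C[C@@H](OCc3ccc(OC)cc3)[C@@H]12 | intermediate
25 | (3S,6R,7R,8R)-3-[(tert-butyldimethylsilyl)oxy]-13-(dimethylamino)-8-[(4-methoxyphenyl)methoxy]germacra-1(10)E,4Z-dien-12,6-olide (C11 epimers) | CN(C)CC1C(=O)O[C@@H]2/C=C(/C)[C@@H](O[Si](C)(C)C(C)(C)C)C/C=C(C)/C[C@@H](OCc3ccc(OC)cc3)[C@@H]12 | intermediate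
26 | trimethylammonium iodide of 25 (formed in the flask) | [I-].C[N+](C)(C)CC1C(=O)O[C@@H]2/C=C(/C)[C@@H](O[Si](C)(C)C(C)(C)C)C/C=C(C)/C[C@@H](OCc3ccc(OC)cc3)[C@@H]12 | intermediate
27 | (3S,6R,7R,8R)-3-[(tert-butyldimethylsilyl)oxy]-8-[(4-methoxyphenyl)methoxy]germacra-1(10)E,4Z,11(13)-trien-12,6-olide | C=C1C(=O)O[C@@H]2/C=C(/C)[C@@H](O[Si](C)(C)C(C)(C)C)C/C=C(C)/C[C@@H](OCc3ccc(OC)cc3)[C@@H]12 | intermediate
28 | (3S,6R,7R,8R)-3-[(tert-butyldimethylsilyl)oxy]-8-hydroxygermacra-1(10)E,4Z,11(13)-trien-12,6-olide | C=C1C(=O)O[C@@H]2/C=C(/C)[C@@H](O[Si](C)(C)C(C)(C)C)C/C=C(C)/C[C@@H](O)[C@@H]12 | intermediate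
29 | acetaldehyde | CC=O | starting material
30 | tert-butyl acrylate | C=CC(=O)OC(C)(C)C | starting material
31 | tert-butyl 3-hydroxy-2-methylidenebutanoate (racemic) | C=C(C(C)O)C(=O)OC(C)(C)C | intermediate
32 | tert-butyl (2Z)-2-(bromomethyl)but-2-enoate | CC(C)(C)OC(=O)/C(=C/C)CBr | intermediate
33 | (tert-butyldimethylsilyloxy)acetaldehyde | O=CCO[Si](C)(C)C(C)(C)C | starting material
34 | tert-butyl 4-[(tert-butyldimethylsilyl)oxy]-3-hydroxy-2-methylidenebutanoate (racemic) | C=C(C(O)CO[Si](C)(C)C(C)(C)C)C(=O)OC(C)(C)C | intermediate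
35 | tert-butyl (2Z)-2-(bromomethyl)-4-[(tert-butyldimethylsilyl)oxy]but-2-enoate | CC(C)(C)OC(=O)/C(=C/CO[Si](C)(C)C(C)(C)C)CBr | intermediate
36 | tert-butyl (2E)-2-(acetoxymethyl)-4-[(tert-butyldimethylsilyl)oxy]but-2-enoate | CC(C)(C)OC(=O)/C(=C/CO[Si](C)(C)C(C)(C)C)COC(C)=O | intermediate
37 | trimethylsilyl (2E)-2-(acetoxymethyl)-4-[(tert-butyldimethylsilyl)oxy]but-2-enoate (formed in the flask) | C[Si](C)(C)OC(=O)/C(=C/CO[Si](C)(C)C(C)(C)C)COC(C)=O | intermediate
38 | (2E)-2-(acetoxymethyl)-4-[(tert-butyldimethylsilyl)oxy]but-2-enoic acid | OC(=O)/C(=C/CO[Si](C)(C)C(C)(C)C)COC(C)=O | intermediate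
39 | cesium carboxylate of 38 (formed in the flask) | [Cs+].[O-]C(=O)/C(=C/CO[Si](C)(C)C(C)(C)C)COC(C)=O | intermediate
40 | tert-butyl (2E)-2-[({(2E)-2-(acetoxymethyl)-4-[(tert-butyldimethylsilyl)oxy]but-2-enoyl}oxy)methyl]but-2-enoate | CC(C)(C)OC(=O)/C(=C/C)COC(=O)/C(=C/CO[Si](C)(C)C(C)(C)C)COC(C)=O | intermediate
41 | trimethylsilyl ester corresponding to 40 (formed in the flask) | C[Si](C)(C)OC(=O)/C(=C/C)COC(=O)/C(=C/CO[Si](C)(C)C(C)(C)C)COC(C)=O | intermediate
42 | (2E)-2-[({(2E)-2-(acetoxymethyl)-4-[(tert-butyldimethylsilyl)oxy]but-2-enoyl}oxy)methyl]but-2-enoic acid | OC(=O)/C(=C/C)COC(=O)/C(=C/CO[Si](C)(C)C(C)(C)C)COC(C)=O | intermediate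
43 | mixed anhydride of 42 with 2,4,6-trichlorobenzoic acid (formed in the flask) | O=C(OC(=O)/C(=C/C)COC(=O)/C(=C/CO[Si](C)(C)C(C)(C)C)COC(C)=O)c1c(Cl)cc(Cl)cc1Cl | intermediate
44 | (3S,6R,7R,8R)-3-[(tert-butyldimethylsilyl)oxy]-8-{(2E)-2-[({(2E)-2-(acetoxymethyl)-4-[(tert-butyldimethylsilyl)oxy]but-2-enoyl}oxy)methyl]but-2-enoyloxy}germacra-1(10)E,4Z,11(13)-trien-12,6-olide | C=C1C(=O)O[C@@H]2/C=C(/C)[C@@H](O[Si](C)(C)C(C)(C)C)C/C=C(C)/C[C@@H](OC(=O)/C(=C/C)COC(=O)/C(=C/CO[Si](C)(C)C(C)(C)C)COC(C)=O)[C@@H]12 | intermediate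
45 | (1R,3S,6R,7R,8R,10R)-3-[(tert-butyldimethylsilyl)oxy]-1,10-epoxy-8-{(2E)-2-[({(2E)-2-(acetoxymethyl)-4-[(tert-butyldimethylsilyl)oxy]but-2-enoyl}oxy)methyl]but-2-enoyloxy}germacra-4Z,11(13)-dien-12,6-olide | C=C1C(=O)O[C@@H]2/C=C(/C)[C@@H](O[Si](C)(C)C(C)(C)C)C[C@H]3O[C@]3(C)C[C@@H](OC(=O)/C(=C/C)COC(=O)/C(=C/CO[Si](C)(C)C(C)(C)C)COC(C)=O)[C@@H]12 | intermediate
46 | (1R,3S,6R,7R,8R,10R)-1,10-epoxy-3-hydroxy-8-{(2E)-2-[({(2E)-2-(acetoxymethyl)-4-hydroxybut-2-enoyl}oxy)methyl]but-2-enoyloxy}germacra-4Z,11(13)-dien-12,6-olide (CNP0193678.1) | C=C1C(=O)O[C@@H]2/C=C(/C)[C@@H](O)C[C@H]3O[C@]3(C)C[C@@H](OC(=O)/C(=C/C)COC(=O)/C(=C/CO)COC(C)=O)[C@@H]12 | target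

**Step count**
Total: 24 steps. Longest linear sequence: 14 steps from (S)-carvone (steps 1–4, 7–13, 22–24).

**Steps most likely to fail**

Step 9. The risk is poor facial selectivity: if the lithium chelate between O6 and the C8 ether oxygen does not control the enolate conformation, the electrophile would enter on the other face of C7. The fallback sets out from 18 and returns to the route at 21. The alkylation is run as described and the C7 epimer F1 is accepted. F1 is converted with Me3SiOTf and Et3N (CH2Cl2, 0 °C, soft enolisation without a free β-alkoxy enolate) into the C6 trimethylsilyl enol ether F2. Kinetic protonation of F2 (Bu4NF/AcOH, THF, −78 °C) should deliver hydrogen to the exposed face that the electrophile had used, which inverts C7 and gives 21, so that C7 is set by protonation instead of by alkylation.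

Step 10. The risk is hydride delivery to the other face of the C6 carbonyl, which would give the 6S alcohol and, after ring closure, a cis-fused lactone. The fallback sets out from 21 and returns to the route at 23. The reduction is run as described and the cis-fused lactone F3 is opened with LiOH (THF/H2O, 0 °C) to the hydroxy acid F4. Mitsunobu lactonisation of F4 (PPh3, DIAD, THF, high dilution) activates the C6 hydroxyl and closes the ring by intramolecular SN2 attack of the carboxylate with inversion at C6, giving 23.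

Step 4. The risk is unselective allylic oxidation: attack at the C3–H next to the silyl ether or at the isopropenyl group, or over-oxidation, instead of clean conversion of the C6 methylene. The fallback sets out from 5 and returns to the route at 6. Epoxidation of the ring olefin of 5 with 3-chloroperbenzoic acid (CH2Cl2, 0 °C, anti to the silyloxy group) gives the epoxide F5. Opening of F5 at the secondary carbon C5 with PhSeNa (from (PhSe)2 and NaBH4, EtOH) gives the hydroxy selenide F6. Oxidation with H2O2 and syn elimination of the selenoxide towards C6 gives the tertiary allylic alcohol F7. Oxidative 1,3-transposition of F7 with pyridinium chlorochromate, C5H5NH[CrO3Cl], in CH2Cl2 gives enone 6.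

**Further compounds**
F1 | step 9 | methyl (3S,7S,8R)-3-[(tert-butyldimethylsilyl)oxy]-8-[(4-methoxyphenyl)methoxy]-6-oxo-13-norgermacra-1(10)E,4Z-dien-12-oate (C7 epimer of 21) | COC(=O)C[C@@H]1C(=O)/C=C(/C)[C@@H](O[Si](C)(C)C(C)(C)C)C/C=C(C)/C[C@H]1OCc1ccc(OC)cc1
F2 | step 9 | methyl (3S,8R)-3-[(tert-butyldimethylsilyl)oxy]-8-[(4-methoxyphenyl)methoxy]-6-[(trimethylsilyl)oxy]-13-norgermacra-1(10)E,4Z,6-trien-12-oate (C5 and C8 trans on C6=C7) | COC(=O)C/C1=C(O[Si](C)(C)C)\C=C(\C)[C@@H](O[Si](C)(C)C(C)(C)C)C/C=C(C)/C[C@H]1OCc1ccc(OC)cc1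
F3 | step 10 | (3S,6S,7R,8R)-3-[(tert-butyldimethylsilyl)oxy]-8-[(4-methoxyphenyl)methoxy]-13-norgermacra-1(10)E,4Z-dien-12,6-olide (cis-fused C6 epimer of 23) | C1C(=O)O[C@H]2/C=C(/C)[C@@H](O[Si](C)(C)C(C)(C)C)C/C=C(C)/C[C@@H](OCc3ccc(OC)cc3)[C@@H]12
F4 | step 10 | (3S,6S,7S,8R)-3-[(tert-butyldimethylsilyl)oxy]-6-hydroxy-8-[(4-methoxyphenyl)methoxy]-13-norgermacra-1(10)E,4Z-dien-12-oic acid (C7 geometry as in 21) | OC(=O)C[C@H]1[C@@H](O)/C=C(/C)[C@@H](O[Si](C)(C)C(C)(C)C)C/C=C(C)/C[C@H]1OCc1ccc(OC)cc1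
F5 | step 4 | tert-butyldimethyl{[1-methyl-4-(prop-1-en-2-yl)-7-oxabicyclo[4.1.0]heptan-2-yl]oxy}silane, oxirane anti to the silyloxy group, other centres as in 5 | C1[C@@H]2O[C@]2(C)[C@@H](O[Si](C)(C)C(C)(C)C)C[C@@H]1C(C)=C
F6 | step 4 | 2-[(tert-butyldimethylsilyl)oxy]-1-methyl-6-(phenylselanyl)-4-(prop-1-en-2-yl)cyclohexan-1-ol, hydroxyl and selanyl groups trans, other centres as in 5 | C1[C@@H]([Se]c2ccccc2)[C@](C)(O)[C@@H](O[Si](C)(C)C(C)(C)C)C[C@@H]1C(C)=C
F7 | step 4 | 6-[(tert-butyldimethylsilyl)oxy]-1-methyl-4-(prop-1-en-2-yl)cyclohex-2-en-1-ol, carbinol centre as in F6, other centres as in 5 | C1=C[C@](C)(O)[C@@H](O[Si](C)(C)C(C)(C)C)C[C@@H]1C(C)=C
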